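The cyclohexene is disconnected at C1–C2 and C3–C4. The feature exploited is the tertiary carbinol C1, which carries the branch carbon C7 and sits beside the trans C2/C3 diester. C1, its hydroxyl and C7 map onto C3, the hydroxyl and the lactone carbonyl of 3-hydroxy-2-pyrone, while C2–C3 is an E enone that already bears the C3 benzoate. One base-catalysed [4+2] cycloaddition of the free hydroxypyrone with (E)-4-(benzoyloxy)but-3-en-2-one closes the six-membered carbocycle as a lactone-bridged bicyclo[2.2.2]octene and sets C1 to C4. The acetyl later becomes the C2 acetate; the bridge supplies C7 and, through an epoxide on the bridge face, the C6 oxygen.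

Key step: step 2

Remark on labels: ring atoms carry the target locants throughout (C1 carbinol carbon with branch C7, C2 acetate, C3 benzoate, C4=C5, C6 acetate). β is the face of the carbocycle on which C7 and the lactone bridge lie; α is the other face.

Assumption: the route is written for the thiourea pseudoenantiomer that gives the enantiomer drawn for 5.

Step 1
Reactants: 1 benzoic acid; 2 but-3-yn-2-one
Product: 3 (E)-4-(benzoyloxy)but-3-en-2-one
Conditions: DABCO (10 mol %), CH2Cl2, 0 °C → rt
Reagents that add atoms: none
Why: Tertiary-amine-catalysed oxa-Michael addition of a carboxylic acid to an ynone (the amine adds first and the carboxylate displaces it by addition–elimination) should give the β-acyloxy enone as the thermodynamically preferred E isomer.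

Step 2
Reactants: 4 3-hydroxy-2H-pyran-2-one; 3 (E)-4-(benzoyloxy)but-3-en-2-one
Product: 5 (1R,4R,7S,8S)-8-acetyl-4-hydroxy-3-oxo-2-oxabicyclo[2.2.2]oct-5-en-7-yl benzoate (C1 hydroxyl, α/endo acetyl on C2, β/exo benzoate on C3, lactone oxygen on C4, C5=C6)
Conditions: the N-[3,5-bis(trifluoromethyl)phenyl]thiourea of 9-epi-amino-9-deoxyquinidine or of 9-epi-amino-9-deoxyquinine (10 mol %, whichever leads to 5 as drawn), Et2O–CH2Cl2, −30 °C; cold filtration through silica
Reagents that add atoms: none
Why: The quinuclidine nitrogen deprotonates the 3-hydroxyl of 4, and the ion-paired oxidodiene bonds through its distal carbon (pyrone C6, future C4) to the benzoyloxy-bearing β-carbon of 3 (future C3) while the oxido-bearing carbon (pyrone C3, future C1) bonds to the α-carbon (future C2) in a strongly asynchronous [4+2] whose stepwise limit is Michael addition followed by aldol closure. The closest known reaction type is the cinchona-base-catalysed Diels–Alder reaction of 3-hydroxy-2-pyrones with enones and other electron-poor alkenes. The one new ring, the carbocycle C1–C6, closes by cycloaddition suprafacial on both partners (6-exo-trig aldol in the stepwise limit) and leaves the lactone as a two-atom bridge between C1 and C4. C1 and C4 are fixed together by the diene face that the chiral ion pair exposes, the trans C2/C3 relation is inherited from the E alkene, and the endo (α) acetyl should result from the thiourea-bound ketone lying under the diene beside the ammonium–oxide contact. Regiochemistry is secured by the oxido donor of the diene and the acetyl acceptor of the dienophile; the step also needs C–C bonding to outrun benzoyl transfer to the pyrone oxygen and loss of benzoate, which the low temperature, the aprotic medium, a catalyst without a free hydroxyl and early removal of the base should secure.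

Step 3
Reactants: 5 lactone-bridged adduct
Product: 7 5,6β-epoxy C2-acetate lactone, via β-epoxy ketone 6 (not isolated)
Conditions: mCPBA (4 equiv), CH2Cl2, 0 °C → rt, then 40 °C
Reagents that add atoms: 3-chloroperbenzoic acid (mCPBA), OOC(=O)c1cccc(Cl)c1
Why: Prilezhaev epoxidation should occur first on the alkene face turned toward the flat lactone bridge (the α face is covered by the endo acetyl), which also removes the path to thermal loss of CO2, and the slower Baeyer–Villiger oxidation then inserts oxygen between C2 and the acetyl carbonyl with migration of the secondary carbon in preference to methyl and with retention at C2.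

Step 4
Reactants: 7 5,6β-epoxy C2-acetate lactone
Product: 9 (1R,2S,3R,6S)-2-acetoxy-3-(benzoyloxy)-1,6-dihydroxycyclohex-4-ene-1-carboxylic acid (target locants), via trans-iodohydrin 8 (not isolated)
Conditions: LiI, AcOH, THF, rt; then Zn dust, 0 °C → rt
Reagents that add atoms: lithium iodide, [Li+].[I-] (its iodine enters intermediate 8 and leaves again; 9 gains only hydrogen)
Why: Iodide should open the epoxide by SN2 attack at C5, whose rear side faces only the α hydrogen of C3 whereas the rear of C6 is screened by the α acetate on C2 and the quaternary C1, and zinc then effects a Boord/Fischer–Zach-type reductive β-elimination in which the C5 organozinc expels the lactone carboxylate at C4 and not the free hydroxyl at C6, so that the alkene moves to C4=C5, the lactone opens and the C6 oxygen stays β, cis to C7.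

Step 5
Reactants: 9 hydroxy acid
Product: 10 (1R,2S,3R,6S)-2-acetoxy-3-(benzoyloxy)-1-(hydroxymethyl)cyclohex-4-ene-1,6-diol (target locants)
Conditions: BH3·THF (2.5 equiv), THF, 0 °C; then H2O
Reagents that add atoms: none
Why: Chemoselective borane reduction of a carboxylic acid, which leaves esters untouched; the α-hydroxy acid reacts through a cyclic acyloxyborane and should be reduced at 0 °C before the electron-poor C4=C5 alkene, flanked by two allylic oxygens, is hydroborated.

Step 6
Reactants: 10 triol
Product: 11 [(1R,2S,3R,6S)-2-acetoxy-3-(benzoyloxy)-1,6-dihydroxycyclohex-4-en-1-yl]methyl benzoate (target locants)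
Conditions: BzCl (1.05 equiv), pyridine, CH2Cl2, −40 → 0 °C
Reagents that add atoms: benzoyl chloride, O=C(Cl)c1ccccc1
Why: Selective acylation, since the primary C7 hydroxyl should be benzoylated well before the secondary allylic C6 hydroxyl and the tertiary C1 hydroxyl when one equivalent of acid chloride is used at low temperature.

Step 7
Reactants: 11 C7 monobenzoate
Product: 12 [(1R,2S,3R,6S)-2,6-diacetoxy-3-(benzoyloxy)-1-hydroxycyclohex-4-en-1-yl]methyl benzoate (target locants), CNP0221209.1
Conditions: Ac2O, pyridine, DMAP (cat.), CH2Cl2, 0 °C → rt
Reagents that add atoms: acetic anhydride, CC(=O)OC(C)=O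
Why: Standard pyridine/DMAP acetylation of the secondary allylic C6 alcohol, under which the hindered tertiary C1 hydroxyl should stay free and no stereocentre is touched.

Compound list
1 | benzoic acid | OC(=O)c1ccccc1 | starting material
2 | but-3-yn-2-one | CC(=O)C#C | starting material
3 | (E)-4-(benzoyloxy)but-3-en-2-one | CC(=O)/C=C/OC(=O)c1ccccc1 | intermediate
4 | 3-hydroxy-2H-pyran-2-one | O=C1OC=CC=C1O | starting material
5 | (1R,4R,7S,8S)-8-acetyl-4-hydroxy-3-oxo-2-oxabicyclo[2.2.2]oct-5-en-7-yl benzoate | O[C@@]12C=C[C@@H](OC1=O)[C@@H](OC(=O)c1ccccc1)[C@@H]2C(C)=O | intermediate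
6 | 5,6β-epoxide of 5 (epoxide on the lactone-bridge face, C2 acetyl kept) | O[C@@]12[C@H]3O[C@H]3[C@@H](OC1=O)[C@@H](OC(=O)c1ccccc1)[C@@H]2C(C)=O | intermediate
7 | 5,6β-epoxy lactone with α acetate on C2, β benzoate on C3 and free C1 hydroxyl | O[C@@]12[C@H]3O[C@H]3[C@@H](OC1=O)[C@@H](OC(=O)c1ccccc1)[C@@H]2OC(C)=O | intermediate
8 | iodohydrin of 7 (α iodide on C5, β hydroxyl on C6, lactone intact) | O[C@@]12[C@@H](O)[C@H](I)[C@@H](OC1=O)[C@@H](OC(=O)c1ccccc1)[C@@H]2OC(C)=O | intermediate
9 | (1R,2S,3R,6S)-2-acetoxy-3-(benzoyloxy)-1,6-dihydroxycyclohex-4-ene-1-carboxylic acid (target locants) | O[C@H]1C=C[C@@H](OC(=O)c2ccccc2)[C@H](OC(C)=O)[C@@]1(O)C(O)=O | intermediate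
10 | (1R,2S,3R,6S)-2-acetoxy-3-(benzoyloxy)-1-(hydroxymethyl)cyclohex-4-ene-1,6-diol (target locants) | O[C@H]1C=C[C@@H](OC(=O)c2ccccc2)[C@H](OC(C)=O)[C@@]1(O)CO | intermediate
11 | [(1R,2S,3R,6S)-2-acetoxy-3-(benzoyloxy)-1,6-dihydroxycyclohex-4-en-1-yl]methyl benzoate (target locants) | O[C@H]1C=C[C@@H](OC(=O)c2ccccc2)[C@H](OC(C)=O)[C@@]1(O)COC(=O)c1ccccc1 | intermediate
12 | [(1R,2S,3R,6S)-2,6-diacetoxy-3-(benzoyloxy)-1-hydroxycyclohex-4-en-1-yl]methyl benzoate (target locants) | CC(=O)O[C@H]1C=C[C@@H](OC(=O)c2ccccc2)[C@H](OC(C)=O)[C@@]1(O)COC(=O)c1ccccc1 | target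

Total step count: 7. Longest linear sequence: 7 steps (steps 1 to 7; the pyrone 4 enters at step 2).

Steps most likely to fail

Step 2. Benzoyl transfer from the vinylogous anhydride 3 to the pyrone oxygen, and expulsion of benzoate from the Michael-type intermediate or from the adduct, may compete with ring closure; control of endo/exo orientation and of the absolute sense may also be insufficient. The fallback is a base-free cycloaddition followed by separation of enantiomers. It sets out from 4, which is silylated (Et3SiCl, imidazole, CH2Cl2) to 3-(triethylsilyloxy)-2H-pyran-2-one F1, a neutral diene with the donor on the same terminus. Its normal-demand Diels–Alder reaction with 3 under high pressure (about 12 kbar, CH2Cl2, rt) should give, with the same regiochemistry and the acetyl endo, the racemic triethylsilyl ether of the adduct F2. The enantiomers are separated by preparative chromatography on a chiral stationary phase, and HF·pyridine (THF, 0 °C) frees the tertiary alcohol of the required enantiomer, which returns the route to 5.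

Step 4. Iodide may open the epoxide at the wrong carbon or be pre-empted by participation of the neighbouring C2 acetate, and the organozinc may expel the C6 hydroxyl and so restore the C5=C6 alkene. The fallback opens the lactone first and then runs the classical epoxy-iodide reductive elimination on the monocycle. It sets out from 7: hydroxyl-directed borane reduction of the α-hydroxy lactone (BH3·SMe2, cat. NaBH4, THF, 0 °C), which should spare the acetate and the benzoate, gives the 5,6β-epoxy triol with free C7, C4 and C1 hydroxyls F3. Benzoylation of the primary hydroxyl (BzCl, pyridine, CH2Cl2, −40 °C) gives the C7 benzoate of that epoxy triol F4. Appel-type iodination of the C4 hydroxyl with inversion (I2, PPh3, imidazole, toluene) gives the 4α-iodo-5,6β-epoxide F5. Zn dust in EtOH then removes iodide and opens the epoxide, placing the alkene at C4=C5 and leaving the β hydroxyl on C6, which returns the route to 11 (steps 5 and 6 are bypassed).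

Step 5. Hydroboration of the ring alkene may compete with reduction of the carboxyl group. The fallback uses a nucleophilic hydride on an activated acid. It sets out from 9: ethyl chloroformate and N-methylmorpholine (THF, −15 °C) convert the carboxyl group into the mixed ethyl carbonic anhydride of 9 F6, which NaBH4 in THF–H2O at 0 °C reduces to the primary alcohol without touching the alkene, returning the route to 10.

Further compounds
F1 | step 2 | 3-(triethylsilyloxy)-2H-pyran-2-one | CC[Si](CC)(CC)OC1=CC=COC1=O
F2 | step 2 | triethylsilyl ether of 5 at the C1 oxygen (formed as the racemate; the enantiomer shown is the one kept) | CC[Si](CC)(CC)O[C@@]12C=C[C@@H](OC1=O)[C@@H](OC(=O)c1ccccc1)[C@@H]2C(C)=O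
F3 | step 4 | 5,6β-epoxy triol: C1(OH)(CH2OH), α acetate on C2, β benzoate on C3, β hydroxyl on C4 | [C@H]12O[C@H]1[C@@H](O)[C@@H](OC(=O)c1ccccc1)[C@H](OC(C)=O)[C@@]2(O)CO
F4 | step 4 | C7 benzoate of F3 | [C@H]12O[C@H]1[C@@H](O)[C@@H](OC(=O)c1ccccc1)[C@H](OC(C)=O)[C@@]2(O)COC(=O)c1ccccc1
F5 | step 4 | 4α-iodo-5,6β-epoxide derived from F4 | [C@H]12O[C@H]1[C@H](I)[C@@H](OC(=O)c1ccccc1)[C@H](OC(C)=O)[C@@]2(O)COC(=O)c1ccccc1
F6 | step 5 | mixed ethyl carbonic anhydride of acid 9 | O[C@H]1C=C[C@@H](OC(=O)c2ccccc2)[C@H](OC(C)=O)[C@@]1(O)C(=O)OC(=O)OCC
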